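**Retrosynthetic overview**

1. Rings are lettered A to G from the 2,4,6-trihydroxyphenyl end. The last disconnections are the eighteen O-methyl groups and the ring D–O–ring E ether, which is cut into a ring A–D aryl bromide and a ring E–F–G phenol.
2. The plan rests on ring E: five contiguous oxygen-bearing carbons (C1–O–ring D, C6–O–ring F, C3/C4/C5–OH) and one C–H (C2). These six carbons are the four carbons of squaric acid plus the C(OMe)=CH2 carbons of methyl vinyl ether.
3. Ring E is therefore grown on the phenolic oxygen of a ring F–G phenol: an aryloxy/methoxy squarate takes up 1-methoxyvinyllithium, and the cyclobutenone is ring-expanded thermally (new bond C1–C2 of ring E), leaving the only free OH at C1.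
4. The ring F–G phenol comes from syringaldehyde by O-arylation and Baeyer–Villiger oxidation. The ring A–D bromide is built by repeating "hindered phenol + bromobenzaldehyde, then Baeyer–Villiger" (A to B to C), then adding ring D by Chan–Lam coupling with a bromoarylboronic acid.
5. Ring formation order: only ring E is constructed (step 6); rings A, B, C, D, F and G are purchased arenes.

Key step: step 6

Remark: the target has no stereocentre. The one stereocentre met on the way (the quaternary carbon of 12 and 13, racemic) is erased in step 6. 2,4,6-Trimethoxyphenol and 4-bromo-2,6-dimethoxybenzaldehyde are assumed to be purchasable.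

**Route**

Step 1
Reactants: 1 syringaldehyde; 2 3,4,5-trimethoxyphenylboronic acid
Product: 3 3,5-dimethoxy-4-(3,4,5-trimethoxyphenoxy)benzaldehyde
Conditions: Cu(OAc)2 (20 mol %), pyridine, 4 Å MS, O2 (1 atm), CH2Cl2, rt
Reagents that add atoms: none
Why: Chan–Lam oxidative O-arylation, in which the di-ortho-methoxy phenoxide binds divalent copper, the unhindered boronic acid transmetalates and the ether is released by reductive elimination, the aldehyde being inert.

Step 2
Reactants: 3 3,5-dimethoxy-4-(3,4,5-trimethoxyphenoxy)benzaldehyde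
Product: 5 3,5-dimethoxy-4-(3,4,5-trimethoxyphenoxy)phenol (ring F–G phenol), via aryl formate 4 (not isolated)
Conditions: mCPBA, CH2Cl2, 0 °C to rt; then K2CO3 (cat.), MeOH, rt
Reagents that add atoms: mCPBA, O=C(OO)c1cccc(Cl)c1
Why: Baeyer–Villiger (Dakin-type) oxidation in which the electron-rich aryl group migrates in preference to hydride, followed by transesterification of the formate with methanol.

Step 3
Reactants: 6 squaric acid
Product: 7 3,4-dichlorocyclobut-3-ene-1,2-dione (squaryl dichloride)
Conditions: (COCl)2, DMF (cat.), CH2Cl2, 40 °C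
Reagents that add atoms: oxalyl chloride, ClC(=O)C(Cl)=O
Why: Vilsmeier-type activation converts both vinylogous acid hydroxyls into vinylogous acid chlorides, a standard preparation of this dichloride.

Step 4
Reactants: 7 squaryl dichloride; 5 ring F–G phenol
Product: 9 3-[3,5-dimethoxy-4-(3,4,5-trimethoxyphenoxy)phenoxy]-4-methoxycyclobut-3-ene-1,2-dione, via chlorosquarate 8 (not isolated)
Conditions: MeOH (1.0 equiv), CH2Cl2, 0 °C to rt, N2 purge; then 5, iPr2NEt, CH2Cl2, −40 to 0 °C
Reagents that add atoms: methanol, CO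
Why: Two successive addition–elimination substitutions at vinylogous acid chloride carbons, the first stopping after one methanol because the new methoxy donor deactivates the second chloride, and the second using the phenoxide of 5 to displace chloride, a far better leaving group than methoxide.

Step 5
Reactants: 9 aryloxy methoxy squarate; 10 methyl vinyl ether
Product: 13 2-[3,5-dimethoxy-4-(3,4,5-trimethoxyphenoxy)phenoxy]-3,4-dimethoxy-4-(1-methoxyethenyl)cyclobut-2-en-1-one (racemic), via 1-methoxyvinyllithium 11 (not isolated), via lithium alkoxide 12 (not isolated)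
Conditions: 10 (excess), t-BuLi, THF, −78 to 0 °C; then add to 9, THF, −78 °C; then MeOTf, −78 to 0 °C; Et3N-deactivated silica
Reagents that add atoms: methyl trifluoromethanesulfonate, COS(=O)(=O)C(F)(F)F
Why: 1,2-Addition of an alkenyllithium to a squarate carbonyl with in-flask O-methylation of the alkoxide, attack being expected at the carbonyl conjugated to the weaker aryloxy donor and flanked by the small methoxy-bearing carbon (the more ketone-like and less hindered one), while the new quaternary stereocentre forms as a racemate that step 6 erases.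

Step 6
Reactants: 13 2-aryloxy-3,4-dimethoxy-4-(1-methoxyethenyl)cyclobut-2-en-1-one
Product: 16 2-[3,5-dimethoxy-4-(3,4,5-trimethoxyphenoxy)phenoxy]-3,4,5-trimethoxyphenol (ring E–F–G phenol), via dienylketene 14 (not isolated), via cyclohexadienone 15 (not isolated)
Conditions: degassed p-xylene (0.01 M), 138 °C, argon
Reagents that add atoms: none
Why: Heating should open the cyclobutenone by conrotatory 4π electrocyclic cleavage of the bond between the carbonyl carbon and the quaternary carbon; the 4-methoxy donor rotates outward and the 1-methoxyvinyl group inward, giving the (Z)-dienylketene 14. A thermally allowed disrotatory 6π electrocyclisation then joins the ketene carbon to the terminal CH2 carbon and closes ring E as cyclohexa-2,4-dienone 15, which enolises irreversibly to the phenol. The closest known reaction is the Moore rearrangement of squarate-derived 4-alkenyl-4-alkoxy (or 4-hydroxy) cyclobutenones to highly oxygenated phenols and hydroquinones. No stereocentre is created and the racemic quaternary centre of 13 disappears. The step needs torquoselectivity, which the methoxy donor on the sp3 carbon secures, and the right constitution (aryloxy on the carbon next to the carbonyl, fixed in step 5), so that the single free OH ends up ortho to the ring F oxygen and next to the only C–H. High dilution in degassed solvent should keep the phenol formed from acylating on the ketene.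

Step 7
Reactants: 17 2,4,6-trimethoxyphenol; 18 4-bromo-2,6-dimethoxybenzaldehyde
Product: 19 2,6-dimethoxy-4-(2,4,6-trimethoxyphenoxy)benzaldehyde
Conditions: CuI (10 mol %), picolinic acid (20 mol %), K3PO4, DMSO, 90 °C, argon
Reagents that add atoms: none
Why: Ullmann-type copper-catalysed C–O coupling in which the bromide is activated by the para-formyl group and has no ortho substituent, so the hindered electron-rich phenoxide can serve as the nucleophile.

Step 8
Reactants: 19 2,6-dimethoxy-4-(2,4,6-trimethoxyphenoxy)benzaldehyde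
Product: 21 2,6-dimethoxy-4-(2,4,6-trimethoxyphenoxy)phenol (ring A–B phenol), via aryl formate 20 (not isolated)
Conditions: mCPBA, CH2Cl2, 0 °C to rt; then K2CO3 (cat.), MeOH, rt
Reagents that add atoms: mCPBA, O=C(OO)c1cccc(Cl)c1
Why: Baeyer–Villiger oxidation of a benzaldehyde with two ortho methoxy groups and a para aryloxy group, for which aryl migration is strongly favoured, then methanolysis of the formate.

Step 9
Reactants: 22 5-bromo-1,2,3-trimethoxybenzene
Product: 23 6-bromo-2,3,4-trimethoxybenzaldehyde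
Conditions: Cl2CHOMe, TiCl4, CH2Cl2, −10 to 0 °C; then H2O
Reagents that add atoms: dichloromethyl methyl ether, COC(Cl)Cl; water, O
Why: Rieche formylation (Friedel–Crafts type), where the two free positions of 22 are equivalent and each is ortho and para to methoxy groups, so one aldehyde is expected after hydrolysis of the α-chloro ether.

Step 10
Reactants: 21 ring A–B phenol; 23 6-bromo-2,3,4-trimethoxybenzaldehyde
Product: 24 6-[2,6-dimethoxy-4-(2,4,6-trimethoxyphenoxy)phenoxy]-2,3,4-trimethoxybenzaldehyde
Conditions: CuI (10 mol %), picolinic acid (20 mol %), K3PO4, DMSO, 90 °C, argon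
Reagents that add atoms: none
Why: Ullmann-type C–O coupling assisted by the ortho-formyl group, again with the hindered phenol as nucleophile and a bromide that carries only one ortho substituent.

Step 11
Reactants: 24 ring A–B–C aldehyde
Product: 26 6-[2,6-dimethoxy-4-(2,4,6-trimethoxyphenoxy)phenoxy]-2,3,4-trimethoxyphenol (ring A–B–C phenol), via aryl formate 25 (not isolated)
Conditions: mCPBA, CH2Cl2, 0 °C to rt; then K2CO3 (cat.), MeOH, rt
Reagents that add atoms: mCPBA, O=C(OO)c1cccc(Cl)c1
Why: Baeyer–Villiger oxidation of an aldehyde flanked by aryloxy and methoxy groups and para to a third oxygen, so aryl migration to the formate is expected, followed by methanolysis.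

Step 12
Reactants: 27 1-bromo-2,3-dimethoxybenzene
Product: 28 2-(3-bromo-4,5-dimethoxyphenyl)-4,4,5,5-tetramethyl-1,3,2-dioxaborolane
Conditions: [Ir(OMe)(cod)]2 (1.5 mol %), 4,4′-di-tert-butyl-2,2′-bipyridine (3 mol %), B2pin2 (0.55 equiv), THF, 80 °C
Reagents that add atoms: bis(pinacolato)diboron, CC1(C)OB(OC1(C)C)B1OC(C)(C)C(C)(C)O1
Why: Iridium-catalysed C–H borylation is sterically controlled and C5 is the only C–H of 27 without an ortho substituent, while the aryl bromide is tolerated.

Step 13
Reactants: 28 bromoaryl pinacol boronate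
Product: 29 (3-bromo-4,5-dimethoxyphenyl)boronic acid
Conditions: NaIO4, aq. NH4OAc, acetone/H2O, rt
Reagents that add atoms: water, O
Why: Periodate cleaves the pinacol released by hydrolysis and so drives the boronic ester to the free boronic acid needed for Chan–Lam coupling.

Step 14
Reactants: 26 ring A–B–C phenol; 29 (3-bromo-4,5-dimethoxyphenyl)boronic acid
Product: 30 1-bromo-2,3-dimethoxy-5-{6-[2,6-dimethoxy-4-(2,4,6-trimethoxyphenoxy)phenoxy]-2,3,4-trimethoxyphenoxy}benzene (ring A–D bromide)
Conditions: Cu(OAc)2 (50 mol %), pyridine, 4 Å MS, O2 (1 atm), CH2Cl2, rt; 29 in excess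
Reagents that add atoms: none
Why: Chan–Lam O-arylation accepts di-ortho-substituted phenols when the boronic acid has no ortho substituent, and the aryl bromide is untouched under these conditions, which keeps the handle for step 15.

Step 15
Reactants: 30 ring A–D bromide; 16 ring E–F–G phenol
Product: 31 octadeca-O-methyl ether of the target (rings A–G joined)
Conditions: CuI (20 mol %), picolinic acid (40 mol %), K3PO4, DMSO, 100 °C, argon
Reagents that add atoms: none
Why: Ullmann-type copper/picolinic acid C–O coupling between the only free hydroxyl of 16 and the only halide of 30, each partner carrying a single ortho substituent, which is within the known scope of this ligand system.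

Step 16
Reactants: 31 octadeca-O-methyl ether
Product: 32 CNP0130704.0 (target)
Conditions: BBr3 (large excess), CH2Cl2, −78 °C to rt; then H2O, 0 °C, argon, ascorbic acid in the work-up
Reagents that add atoms: none
Why: BBr3 demethylation, in which boron complexes each ether oxygen and bromide attacks the methyl carbon, leaves the diaryl ether bonds intact because they offer no sp3 carbon, and hydrolysis of the aryl borates should release all eighteen phenols.

**Compound list**

1 | syringaldehyde | COc1cc(C=O)cc(OC)c1O | starting material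
2 | 3,4,5-trimethoxyphenylboronic acid | COc1cc(B(O)O)cc(OC)c1OC | starting material
3 | 3,5-dimethoxy-4-(3,4,5-trimethoxyphenoxy)benzaldehyde | COc1cc(C=O)cc(OC)c1Oc1cc(OC)c(OC)c(OC)c1 | intermediate
4 | 3,5-dimethoxy-4-(3,4,5-trimethoxyphenoxy)phenyl formate | O=COc1cc(OC)c(Oc2cc(OC)c(OC)c(OC)c2)c(OC)c1 | intermediate
5 | 3,5-dimethoxy-4-(3,4,5-trimethoxyphenoxy)phenol | Oc1cc(OC)c(Oc2cc(OC)c(OC)c(OC)c2)c(OC)c1 | intermediate
6 | squaric acid | OC1=C(O)C(=O)C1=O | starting material
7 | 3,4-dichlorocyclobut-3-ene-1,2-dione | ClC1=C(Cl)C(=O)C1=O | intermediate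
8 | 3-chloro-4-methoxycyclobut-3-ene-1,2-dione | COC1=C(Cl)C(=O)C1=O | intermediate
9 | 3-[3,5-dimethoxy-4-(3,4,5-trimethoxyphenoxy)phenoxy]-4-methoxycyclobut-3-ene-1,2-dione | COC1=C(Oc2cc(OC)c(Oc3cc(OC)c(OC)c(OC)c3)c(OC)c2)C(=O)C1=O | intermediate
10 | methyl vinyl ether | COC=C | starting material
11 | 1-methoxyvinyllithium | [Li]C(=C)OC | intermediate
12 | lithium 3-aryloxy-1,2-dimethoxy-1-(1-methoxyethenyl)-4-oxocyclobut-2-en-1-olate analogue before methylation (lithium alkoxide of the adduct, racemic) | [Li+].[O-]C1(C(=C)OC)C(OC)=C(Oc2cc(OC)c(Oc3cc(OC)c(OC)c(OC)c3)c(OC)c2)C1=O | intermediate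
13 | 2-[3,5-dimethoxy-4-(3,4,5-trimethoxyphenoxy)phenoxy]-3,4-dimethoxy-4-(1-methoxyethenyl)cyclobut-2-en-1-one (racemic) | C=C(OC)C1(OC)C(OC)=C(Oc2cc(OC)c(Oc3cc(OC)c(OC)c(OC)c3)c(OC)c2)C1=O | intermediate
14 | (3Z)-2-[3,5-dimethoxy-4-(3,4,5-trimethoxyphenoxy)phenoxy]-3,4,5-trimethoxyhexa-1,3,5-trien-1-one (dienylketene) | O=C=C(Oc1cc(OC)c(Oc2cc(OC)c(OC)c(OC)c2)c(OC)c1)/C(OC)=C(OC)\C(OC)=C | intermediate
15 | 2-[3,5-dimethoxy-4-(3,4,5-trimethoxyphenoxy)phenoxy]-3,4,5-trimethoxycyclohexa-2,4-dien-1-one | O=C1CC(OC)=C(OC)C(OC)=C1Oc1cc(OC)c(Oc2cc(OC)c(OC)c(OC)c2)c(OC)c1 | intermediate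
16 | 2-[3,5-dimethoxy-4-(3,4,5-trimethoxyphenoxy)phenoxy]-3,4,5-trimethoxyphenol | Oc1cc(OC)c(OC)c(OC)c1Oc1cc(OC)c(Oc2cc(OC)c(OC)c(OC)c2)c(OC)c1 | intermediate
17 | 2,4,6-trimethoxyphenol | COc1cc(OC)c(O)c(OC)c1 | starting material
18 | 4-bromo-2,6-dimethoxybenzaldehyde | COc1cc(Br)cc(OC)c1C=O | starting material
19 | 2,6-dimethoxy-4-(2,4,6-trimethoxyphenoxy)benzaldehyde | COc1cc(OC)c(Oc2cc(OC)c(C=O)c(OC)c2)c(OC)c1 | intermediate
20 | 2,6-dimethoxy-4-(2,4,6-trimethoxyphenoxy)phenyl formate | COc1cc(OC)c(Oc2cc(OC)c(OC=O)c(OC)c2)c(OC)c1 | intermediate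
21 | 2,6-dimethoxy-4-(2,4,6-trimethoxyphenoxy)phenol | COc1cc(OC)c(Oc2cc(OC)c(O)c(OC)c2)c(OC)c1 | intermediate
22 | 5-bromo-1,2,3-trimethoxybenzene | COc1cc(Br)cc(OC)c1OC | starting material
23 | 6-bromo-2,3,4-trimethoxybenzaldehyde | COc1cc(Br)c(C=O)c(OC)c1OC | intermediate
24 | 6-[2,6-dimethoxy-4-(2,4,6-trimethoxyphenoxy)phenoxy]-2,3,4-trimethoxybenzaldehyde | COc1cc(OC)c(Oc2cc(OC)c(Oc3cc(OC)c(OC)c(OC)c3C=O)c(OC)c2)c(OC)c1 | intermediate
25 | 6-[2,6-dimethoxy-4-(2,4,6-trimethoxyphenoxy)phenoxy]-2,3,4-trimethoxyphenyl formate | COc1cc(OC)c(Oc2cc(OC)c(Oc3cc(OC)c(OC)c(OC)c3OC=O)c(OC)c2)c(OC)c1 | intermediate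
26 | 6-[2,6-dimethoxy-4-(2,4,6-trimethoxyphenoxy)phenoxy]-2,3,4-trimethoxyphenol | COc1cc(OC)c(Oc2cc(OC)c(Oc3cc(OC)c(OC)c(OC)c3O)c(OC)c2)c(OC)c1 | intermediate
27 | 1-bromo-2,3-dimethoxybenzene | COc1cccc(Br)c1OC | starting material
28 | 2-(3-bromo-4,5-dimethoxyphenyl)-4,4,5,5-tetramethyl-1,3,2-dioxaborolane | COc1cc(B2OC(C)(C)C(C)(C)O2)cc(Br)c1OC | intermediate
29 | (3-bromo-4,5-dimethoxyphenyl)boronic acid | COc1cc(B(O)O)cc(Br)c1OC | intermediate
30 | 1-bromo-2,3-dimethoxy-5-{6-[2,6-dimethoxy-4-(2,4,6-trimethoxyphenoxy)phenoxy]-2,3,4-trimethoxyphenoxy}benzene | COc1cc(OC)c(Oc2cc(OC)c(Oc3cc(OC)c(OC)c(OC)c3Oc3cc(OC)c(OC)c(Br)c3)c(OC)c2)c(OC)c1 | intermediate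
31 | octadeca-O-methyl ether of the target | COc1cc(OC)c(Oc2cc(OC)c(Oc3cc(OC)c(OC)c(OC)c3Oc3cc(OC)c(OC)c(Oc4cc(OC)c(OC)c(OC)c4Oc4cc(OC)c(Oc5cc(OC)c(OC)c(OC)c5)c(OC)c4)c3)c(OC)c2)c(OC)c1 | intermediate
32 | CNP0130704.0 | Oc1cc(O)c(Oc2cc(O)c(Oc3cc(O)c(O)c(O)c3Oc3cc(O)c(O)c(Oc4cc(O)c(O)c(O)c4Oc4cc(O)c(Oc5cc(O)c(O)c(O)c5)c(O)c4)c3)c(O)c2)c(O)c1 | target

**Step count**

Total steps: 16. Longest linear sequence: 7 steps (1, 2, 4, 5, 6, 15, 16 from syringaldehyde; equally 7, 8, 10, 11, 14, 15, 16 from 2,4,6-trimethoxyphenol).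

**Three steps most likely to fail**

Step 5. The vinyllithium may attack the other carbonyl, which after ring expansion would put the aryloxy group meta to the new hydroxyl. It may also add in conjugate fashion and expel aryloxide. The fallback removes the regiochemical question by symmetry. It sets out from dichloride 7 and two equivalents of phenol 5 (iPr2NEt, CH2Cl2, −40 to 0 °C), which should give the symmetrical 3,4-bis(aryloxy)cyclobutenedione F1. Addition of 11 at −78 °C and capping with MeOTf, through the lithium alkoxide F2, should give the 2,3-bis(aryloxy)-4-methoxy-4-(1-methoxyethenyl)cyclobutenone F3. One equivalent of NaOMe in MeOH/THF at −20 °C should then exchange only the aryloxy group on the β-carbon of the enone (the vinylogous ester position) by conjugate addition–elimination. This returns to the route at 13 and gives back one equivalent of 5.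

Step 15. Two large, electron-rich partners that each carry an ortho substituent may couple slowly. Reduction of the bromide or oxidation of the phenol could then take over. The fallback reverses the coupling mode and sets out from bromide 30. Palladium-catalysed borylation (Pd(OAc)2, XPhos, B2(OH)4, KOAc, EtOH, 80 °C) should give the ring A–D boronic acid F4. Chan–Lam coupling of F4 with phenol 16 (Cu(OAc)2, pyridine, 4 Å MS, O2, CH2Cl2, rt) comes back to the route at 31.

Step 6. The ketene may be intercepted by the phenol already formed, giving aryl esters. The acid-labile enol ether may be lost before ring opening, or the opening may proceed with the non-productive sense of rotation. The fallback builds ring E from an existing arene and sets out from phenol 5. Ullmann coupling with commercial 2-bromo-3,4,5-trimethoxybenzaldehyde (CuI, picolinic acid, K3PO4, DMSO, 90 °C; the ortho-formyl group activates the hindered bromide) should give the 2-aryloxy-3,4,5-trimethoxybenzaldehyde F5. Baeyer–Villiger oxidation with mCPBA should give the aryl formate F6, and K2CO3 in MeOH returns to the route at 16.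

**Further compounds**

F1 | step 5 | 3,4-bis[3,5-dimethoxy-4-(3,4,5-trimethoxyphenoxy)phenoxy]cyclobut-3-ene-1,2-dione | O=C1C(=O)C(Oc2cc(OC)c(Oc3cc(OC)c(OC)c(OC)c3)c(OC)c2)=C1Oc1cc(OC)c(Oc2cc(OC)c(OC)c(OC)c2)c(OC)c1
F2 | step 5 | lithium alkoxide of the 1-methoxyvinyl adduct of F1 (racemic) | [Li+].[O-]C1(C(=C)OC)C(Oc2cc(OC)c(Oc3cc(OC)c(OC)c(OC)c3)c(OC)c2)=C(Oc2cc(OC)c(Oc3cc(OC)c(OC)c(OC)c3)c(OC)c2)C1=O
F3 | step 5 | 2,3-bis[3,5-dimethoxy-4-(3,4,5-trimethoxyphenoxy)phenoxy]-4-methoxy-4-(1-methoxyethenyl)cyclobut-2-en-1-one (racemic) | C=C(OC)C1(OC)C(Oc2cc(OC)c(Oc3cc(OC)c(OC)c(OC)c3)c(OC)c2)=C(Oc2cc(OC)c(Oc3cc(OC)c(OC)c(OC)c3)c(OC)c2)C1=O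
F4 | step 15 | (2,3-dimethoxy-5-{6-[2,6-dimethoxy-4-(2,4,6-trimethoxyphenoxy)phenoxy]-2,3,4-trimethoxyphenoxy}phenyl)boronic acid | COc1cc(OC)c(Oc2cc(OC)c(Oc3cc(OC)c(OC)c(OC)c3Oc3cc(OC)c(OC)c(B(O)O)c3)c(OC)c2)c(OC)c1
F5 | step 6 | 2-[3,5-dimethoxy-4-(3,4,5-trimethoxyphenoxy)phenoxy]-3,4,5-trimethoxybenzaldehyde | COc1cc(C=O)c(Oc2cc(OC)c(Oc3cc(OC)c(OC)c(OC)c3)c(OC)c2)c(OC)c1OC
F6 | step 6 | 2-[3,5-dimethoxy-4-(3,4,5-trimethoxyphenoxy)phenoxy]-3,4,5-trimethoxyphenyl formate | COc1cc(OC=O)c(Oc2cc(OC)c(Oc3cc(OC)c(OC)c(OC)c3)c(OC)c2)c(OC)c1OC
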